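## The problem

CNP0148734.1 (49) is a bisabolane: a cyclohexane (ring A, C1–C6) joined through C1 to the chain C7–C11, with C14 as the methylidene carbon on C7. In this numbering C2 is the ring methylene, C3 carries the lactone ester, C4 the methyl and a tertiary hydroxyl, C5 an angelate, C6 a free hydroxyl, C8 a carbinol, C10 the second angelate and C11 the dimethyl carbinol; β denotes the face of ring A that carries the C1 chain. Ring A has five stereocentres on six carbons (O4, O5 and O6 β, O3 α), so that in the chair with the chain equatorial the oxygens on C3, C4 and C6 are all axial. C1 can be bought with (S)-carvone and can set C5 (axial hydride delivery), and C5 can then set C4 and C3 (hydroxyl-directed epoxidation, diaxial opening). C6 is contrary: its oxygen must sit cis to the C1 substituent, where no reagent approaches, so it is best made by hydride addition to a C6 ketone from the open α face. C8 and C10 are insulated from the ring and from each other, so both need reagent control. Seven oxygens must end as three esters and four free hydroxyls; the esters cannot be present while organometallics make the carbon–carbon bonds, the angelates drift to tiglates under base or heat, the lactone centre C5' is α to a carbonyl, the cis-vicinal O4/O5/O6 invite acyl migration, and O4 can bridge to C7 in cineole fashion if C7 turns cationic. What opens the structure is C7: it carries three carbon substituents (C1, C14, C8) and C10 is a carbinol two carbons beyond C8, so an ethynyl group on C1 can take up C14 as methyl and C9–C11 as a terminal epoxide, leaving an (E)-C7=C8 olefin from which the C8 carbinol and the methylidene are drawn later.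

## Retrosynthesis

49 ⇒ 48. Only the two Si–O bonds on O6 and O11 are cut. Ending with an acidic fluoride source rather than any base keeps the angelates and the cis-vicinal O5/O6 pair quiet. The forward step must remove a hindered secondary and a tertiary silyl ether without touching three esters.

48 ⇒ 47 ⇒ 46. The C8 carbinol and C7=C14 are traced through the (7R,8R)-epoxide 47 to the (E)-C7=C8 olefin of 46. The neighbouring cuts (a C7 vinyl metal plus a C8 aldehyde, or an aldol at C8–C9) would create C8 with nothing nearby to direct it. A trisubstituted (E)-olefin is the best substrate class for a chiral dioxirane, and homolytic opening at C7 by Cp2TiCl never breaks the C8–O bond. The forward steps must pick one olefin face by reagent control and eliminate toward C14, not C1.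

46 ⇒ 44 + 35. The O3–acyl bond is cut, which removes ten carbons and three stereocentres as acid 35. It is the last ester to go on because 44 then offers one secondary hydroxyl (O3) beside a tertiary one, and because 35 is the costliest acyl partner. The forward reaction is an acylation of an axial, neopentyl-type alcohol by an α-quaternary acid.

44 ⇒ 43 ⇒ 40 + 41. Both angelate O–acyl bonds (O5, O10) are cut together, then the p-methoxybenzyl ether on O3. Triol 40 shows exactly two secondary hydroxyls and one tertiary, so a single acylation with angelic acid 41 can serve both positions. This is shorter than introducing the two angelates in separate operations with a protecting group on O8 in between.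

40 ⇒ 39. The 4,5-acetonide is taken off directly after the coupling, while the molecule still holds only ethers, an olefin and robust silyl groups. The tertiary silyl ether on O11 is therefore chosen as tert-butyldimethylsilyl, which survives this acid step and later keeps O11 from closing a tetrahydrofuran on the C7–C8 epoxide.

39 ⇒ 17 + 36 + 21. C7–C14 and C8–C9 are cut in one operation: ethynyl ring fragment 17, trimethylaluminium 36 and epoxide 21. The alternative of joining C1–C7 would have to form a bond to a ring carbon flanked by an axial oxygen; this cut instead uses a carbon that carvone already supplies. The precursors are a ring with all five ring stereocentres and a five-carbon epoxide with C10. The forward step needs methyl on C7, syn addition, alkenyl transfer and attack at the epoxide CH2.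

17 ⇒ 14 ⇒ 13. The ethynyl group is the isopropenyl group of carvone at a different oxidation level: methyl ketone 14 by oxidative cleavage, then enol phosphate and elimination. The forward sequence must enolise only toward the methyl group so that C1 is not touched.

13 ⇒ 12 ⇒ 11 ⇒ 10 ⇒ 9. The O6 configuration is set on ketone 11. Hydride enters from the α face (equatorial attack, away from the axial O4 of the acetonide) and gives the axial 6β-alcohol 12. The ketone comes from the 6α-alcohol that enolate hydroxylation of carvone provides, so the price of the cis C1/C6 relationship is a desilylation, an oxidation, a reduction and a silylation.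

9 ⇒ 8 ⇒ 7 ⇒ 6 ⇒ 5 ⇒ 4 ⇒ 3 ⇒ 1. O3, O4 and O5 go back to the enone of (S)-carvone 1: Luche reduction (C5), vanadium-directed epoxidation (C4), diaxial hydrolysis at C3, acetonide on the only cis-diol, p-methoxybenzyl on O3. The C6 oxygen is introduced first, by enolate hydroxylation, and silylated so that O3 and O6 stay distinguishable.

21 ⇒ 20 ⇒ 19 ⇒ 18. The epoxide comes from 2-methylbut-3-en-2-ol 18 by silylation, epoxidation and hydrolytic kinetic resolution. A resolution is accepted because the material is cheap and the step count is three.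

35 ⇒ 33 ⇒ 31 ⇒ 29 ⇒ 27 ⇒ 24 + 25. In acid 35 the C5' ethyl group is cut first (lactone enolate alkylation, trans to the C3' methyl), then the lactone C–O bond and the C4'–C5' olefin (Wittig), and finally C2'–C3'. The last cut is an anti-selective catalytic aldol of thioester ketene acetal 24 (from 22) with methyl pyruvate 25, which sets the tertiary carbinol and its neighbour in one step and leaves the two carboxyl termini differentiated as ester and thioester.

## Roads not taken

Alternative 1: The ring bond C1–C2 would be cut. Forward, anodic oxidation of the open-chain bis(methyl enol ether) A1 in methanol would join the two enol-ether β-carbons and give cyclohexane A2, with C3 trapped as a dimethyl ketal and C7 as a dimethyl acetal.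
- Merits: C3 and C7 emerge differentiated at the carbonyl level, and the C7 acetal leads to the C1 ethynyl group through an aldehyde and a mild diazophosphonate homologation, which is gentler than the methyl ketone route used here. The O5/O6 cis-diol is carried in from the chain, so no inversion at C6 is needed; in that respect this road is better.
- Weak points: C1 is created in the radical-cation closure and must come out cis to O6; A1 itself needs the quaternary C4 carbinol and two further stereocentres made in open-chain form; six-membered closures between two enol ethers are less secure than five-membered ones; the C3 ketone must afterwards be reduced to the axial alcohol.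
- Comparison: the chosen plan pays four steps for C6 but takes C1 from carvone and sets C3–C5 by substrate control on a ring whose conformation is known. Alternative 1 also says nothing about the chain.

Alternative 2: The C5=C6 bond would be cut. Forward, the second-generation Grubbs catalyst (H2IMes)(PCy3)Cl2Ru=CHPh would close the 1,7-diene A3 to cyclohexene A4 with loss of ethylene.
- Merits: the metathesis itself is dependable. The C5=C6 olefin lies next to the tertiary C4 hydroxyl, so a hydrogen-bond-directed osmylation (OsO4·TMEDA) could deliver O5 and O6 on the β face in one step. That is a more direct answer to the all-cis O4/O5/O6 array than the oxidation–reduction used here.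
- Weak points: A3 requires C1, C3 and the quaternary C4 to be built by asymmetric open-chain chemistry; the osmylation would have to come syn to the C1 substituent as well; the new diol must then be differentiated (O5 against O6, with O4 competing for any acetonide); C7 is only a silyloxymethyl group and needs oxidation and homologation.
- Comparison: the chosen plan sets against this the chiral-pool ring, in which every oxygen is introduced with the differentiation it needs later.

Alternative 3: The carvone ring would be opened and the C4–C5 bond cut. Forward, SmI2 (divalent samarium) would reduce the aldehyde and the methyl ketone of keto aldehyde A5 and couple the two ketyl carbons to the cis-4,5-diol A6.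
- Merits: A6 already contains the whole chain with C7=C14 and O8 in place, so the late epoxidation and isomerisation of the chosen plan would be unnecessary; the quaternary C4 and C5 form together as the cis-diol. This is the most convergent of the four roads.
- Weak points: both carbonyls of A5 carry an α-silyloxy group (O3 next to C4, O6 next to C5), and samarium ketyls expel α-oxygen substituents in competition with coupling. Such closures usually place the diol anti to both flanking alkoxy groups, which suits O3/O4 but contradicts the cis O5/O6 relationship. Opening and reclosing the ring costs steps, and C8 would need its own stereocontrol earlier.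
- Comparison: the chosen plan keeps the carvone ring intact and accepts two late steps for C8 in exchange for predictable ring stereochemistry.

Key step: step 23

Assumption (chemistry): for the chiral catalysts whose sense of induction is not tied here to a mnemonic (the Ph-pybox tin triflate of step 18, the (salen)Co(OAc) of step 16 and the BINAP–ruthenium complex of one fallback), the enantiomer that gives the drawn product is meant; both antipodes of each are commercial.

## Route

Step 1
Reactants: 1 (S)-carvone
Product: 3 6α-hydroxycarvone [(5R,6R)-6-hydroxy-2-methyl-5-(prop-1-en-2-yl)cyclohex-2-en-1-one; hydroxyl trans to isopropenyl], via potassium dienolate 2 (not isolated)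
Conditions: KN(SiMe3)2, THF, −78 °C; 3-phenyl-2-(phenylsulfonyl)oxaziridine, −78 °C; aq. NH4Cl
Reagents that add atoms: 3-phenyl-2-(phenylsulfonyl)oxaziridine, O=S(=O)(c1ccccc1)N1OC1c1ccccc1
Why: Kinetic α'-deprotonation of the enone and enolate hydroxylation (Davis oxidation); oxygen should enter anti to the isopropenyl group. The C6 configuration made here is temporary, since it is erased at ketone 11, so the minor 6β epimer converges.

Step 2
Reactants: 3 6α-hydroxycarvone
Product: 4 6α-(tert-butyldimethylsilyloxy)carvone
Conditions: t-BuMe2SiCl, imidazole, DMF, rt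
Reagents that add atoms: tert-butyldimethylsilyl chloride, CC(C)(C)[Si](C)(C)Cl
Why: Standard silylation of a secondary alcohol; it keeps O6 apart from O3 and O5 until the acetonide and the benzyl ether are in place.

Step 3
Reactants: 4 6α-(tert-butyldimethylsilyloxy)carvone
Product: 5 allylic alcohol (5β-hydroxy-6α-silyloxy-4-methyl-1β-isopropenylcyclohex-3-ene)
Conditions: NaBH4, CeCl3·7H2O, MeOH, −78 °C
Reagents that add atoms: none
Why: Luche 1,2-reduction; axial hydride delivery to the half-chair enone gives the equatorial 5β-alcohol cis to the isopropenyl group, as in carvone to cis-carveol, and the equatorial 6α-silyloxy group does not oppose it.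

Step 4
Reactants: 5 allylic alcohol
Product: 6 epoxy alcohol (3β,4β-epoxide; O5 β, O6 α)
Conditions: VO(acac)2 (cat.), t-BuOOH, CH2Cl2, 0 °C → rt
Reagents that add atoms: tert-butyl hydroperoxide, CC(C)(C)OO
Why: Vanadium-catalysed hydroxyl-directed epoxidation puts the oxirane on the face of the allylic C5 hydroxyl and leaves the isopropenyl olefin alone; this sets C4.

Step 5
Reactants: 6 epoxy alcohol
Product: 7 triol (3α,4β,5β-trihydroxy-4α-methyl-6α-silyloxy-1β-isopropenylcyclohexane)
Conditions: HClO4 (cat.), THF/H2O, 0 °C → rt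
Reagents that add atoms: water, O
Why: Acid-catalysed epoxide hydrolysis with Fürst–Plattner control: attack at C3 leads directly to the chair with the C1, C5 and C6 substituents equatorial, and the C5 oxygen disfavours positive charge at C4. C3 is therefore inverted (O3 α) and C4 keeps the epoxide oxygen (O4 β).

Step 6
Reactants: 7 triol
Product: 8 4β,5β-acetonide (3α-hydroxyl free)
Conditions: Me2C(OMe)2, PPTS (cat.), CH2Cl2, rt
Reagents that add atoms: 2,2-dimethoxypropane, COC(C)(C)OC
Why: Transketalisation engages the only cis-diol (O4/O5); O3 is trans-diaxial to O4 and cannot bridge, so it is left free.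

Step 7
Reactants: 8 4β,5β-acetonide
Product: 9 3α-(4-methoxybenzyl) ether
Conditions: NaH, 4-MeOC6H4CH2Cl, Bu4NI (cat.), DMF, 0 °C → rt
Reagents that add atoms: 4-methoxybenzyl chloride, COc1ccc(CCl)cc1
Why: Williamson etherification of the single free hydroxyl; the ether withstands the organometallic steps and is removable oxidatively.

Step 8
Reactants: 9 3α-(4-methoxybenzyl) ether
Product: 10 6α-alcohol
Conditions: Bu4NF, THF, rt
Reagents that add atoms: none
Why: Fluoride desilylation; nothing else in 9 is fluoride-labile.

Step 9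
Reactants: 10 6α-alcohol
Product: 11 C6 ketone
Conditions: Dess–Martin periodinane, NaHCO3, CH2Cl2, 0 °C → rt
Reagents that add atoms: none
Why: Neutral, buffered periodinane oxidation; the β,γ-unsaturated ketone is used at once so that neither C1 epimerisation nor conjugation of the isopropenyl group sets in.

Step 10
Reactants: 11 C6 ketone
Product: 12 6β-alcohol (axial; cis to the C1 and C5 substituents)
Conditions: LiBH(s-Bu)3, THF, −78 °C; aq. NH4Cl
Reagents that add atoms: none
Why: Bulky hydride adds equatorially from the α face, away from the axial O4 and the acetonide, giving the axial alcohol; the reduction of isopulegone to neoisopulegol is the model. This sets C6.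

Step 11
Reactants: 12 6β-alcohol
Product: 13 6β-(tert-butyldimethylsilyl) ether
Conditions: t-BuMe2SiOTf, 2,6-lutidine, CH2Cl2, 0 °C
Reagents that add atoms: tert-butyldimethylsilyl triflate, CC(C)(C)[Si](C)(C)OS(=O)(=O)C(F)(F)F
Why: The silyl triflate is needed for the hindered axial hydroxyl.

Step 12
Reactants: 13 6β-(tert-butyldimethylsilyl) ether
Product: 14 methyl ketone (1β-acetyl)
Conditions: K2OsO2(OH)4 (2 mol%), NaIO4, 2,6-lutidine, dioxane/H2O, rt
Reagents that add atoms: sodium periodate, [Na+].[O-]I(=O)(=O)=O
Why: Lemieux–Johnson cleavage of the 1,1-disubstituted olefin; it spares the electron-rich benzyl ether that ozone could attack, and the lutidine buffer protects C1.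

Step 13
Reactants: 14 methyl ketone
Product: 17 ring alkyne (1β-ethynyl-3α-(4-methoxybenzyloxy)-4β,5β-isopropylidenedioxy-4α-methyl-6β-silyloxycyclohexane), via lithium enolate 15 (not isolated), via enol phosphate 16 (not isolated)
Conditions: LiN(i-Pr)2 (1.1 equiv), THF, −78 °C; ClP(O)(OEt)2, −78 °C → rt; LiN(i-Pr)2 (2.3 equiv), −78 °C → rt
Reagents that add atoms: none
Why: Negishi conversion of a methyl ketone into a terminal alkyne: kinetic deprotonation at the methyl group, O-phosphorylation and base-induced elimination of diethyl phosphate. Enolisation away from C1 leaves that stereocentre and the β-silyloxy group untouched.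

Step 14
Reactants: 18 2-methylbut-3-en-2-ol
Product: 19 tert-butyldimethyl[(2-methylbut-3-en-2-yl)oxy]silane
Conditions: t-BuMe2SiOTf, 2,6-lutidine, CH2Cl2, 0 °C → rt
Reagents that add atoms: tert-butyldimethylsilyl triflate, CC(C)(C)[Si](C)(C)OS(=O)(=O)C(F)(F)F
Why: Silylation of a tertiary alcohol with the triflate; the tertiary silyl ether is chosen to survive the later acid step and to resist migration to O10.

Step 15
Reactants: 19 tert-butyldimethyl[(2-methylbut-3-en-2-yl)oxy]silane
Product: 20 racemic tert-butyldimethyl{[2-(oxiran-2-yl)propan-2-yl]oxy}silane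
Conditions: m-CPBA, CH2Cl2, 0 °C → rt
Reagents that add atoms: 3-chloroperoxybenzoic acid, OOC(=O)c1cccc(Cl)c1
Why: Prilezhaev epoxidation of the only olefin.

Step 16
Reactants: 20 racemic epoxide
Product: 21 (S)-tert-butyldimethyl{[2-(oxiran-2-yl)propan-2-yl]oxy}silane
Conditions: (salen)Co(OAc) (trivalent cobalt; salen = N,N'-bis(3,5-di-tert-butylsalicylidene)-1,2-cyclohexanediamine dianion; 1 mol%), H2O (0.55 equiv), THF, 0 °C → rt
Reagents that add atoms: none
Why: Jacobsen hydrolytic kinetic resolution; the catalyst hydrolyses the (R)-epoxide at its CH2 and the (S)-epoxide is recovered, as with other oxiranes bearing a bulky tertiary substituent. This sets C10.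

Step 17
Reactants: 22 S-ethyl propanethioate
Product: 24 (Z)-1-(ethylsulfanyl)-1-(trimethylsilyloxy)prop-1-ene (methyl cis to sulfur), via lithium enolate 23 (not isolated)
Conditions: LiN(i-Pr)2, THF, −78 °C; Me3SiCl, −78 °C → rt
Reagents that add atoms: chlorotrimethylsilane, C[Si](C)(C)Cl
Why: Kinetic enolisation of a thioester and O-silylation give the ketene thioacetal used in catalytic Mukaiyama aldol reactions.

Step 18
Reactants: 24 (Z)-1-(ethylsulfanyl)-1-(trimethylsilyloxy)prop-1-ene; 25 methyl pyruvate
Product: 27 methyl (2S,3R)-4-(ethylsulfanyl)-2-hydroxy-2,3-dimethyl-4-oxobutanoate, via trimethylsilyl ether 26 (not isolated)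
Conditions: Sn(OTf)2 (10 mol%), Ph-pybox (12 mol%), CH2Cl2, −78 °C; 1 M HCl, THF
Reagents that add atoms: none
Why: Evans anti-selective Mukaiyama aldol addition to a pyruvate chelated on divalent tin. The ligand fixes the ketone face (C2') and the open transition state gives the anti relationship of hydroxyl and C3' methyl in the succinate zigzag (the two methyls syn). The termini are left as ester and thioester.

Step 19
Reactants: 27 methyl (2S,3R)-4-(ethylsulfanyl)-2-hydroxy-2,3-dimethyl-4-oxobutanoate
Product: 29 dimethyl (2S,3S,4E)-2-hydroxy-2,3-dimethylhex-4-enedioate, via aldehyde 28 (not isolated)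
Conditions: Et3SiH, Pd/C, CH2Cl2, rt; filter; Ph3P=CHCO2Me, CH2Cl2, rt
Reagents that add atoms: methyl (triphenylphosphoranylidene)acetate, COC(=O)C=P(c1ccccc1)(c1ccccc1)c1ccccc1
Why: Fukuyama reduction takes the thioester, not the ester, to the aldehyde, which is trapped at once by a stabilised Wittig reagent so that the β-hydroxy aldehyde has no time for retro-aldol cleavage or epimerisation.

Step 20
Reactants: 29 dimethyl (2S,3S,4E)-2-hydroxy-2,3-dimethylhex-4-enedioate
Product: 31 methyl (2S,3S)-2,3-dimethyl-6-oxooxane-2-carboxylate, via saturated diester 30 (not isolated)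
Conditions: H2 (1 atm), Pd/C, EtOAc, rt; filter; TsOH·H2O (cat.), PhMe, 80 °C
Reagents that add atoms: none
Why: Olefin hydrogenation, then acid-catalysed lactonisation of the tertiary hydroxyl onto the δ-ester (six-membered ring, helped by the gem-disubstitution); the hindered α-quaternary ester stays.

Step 21
Reactants: 31 methyl (2S,3S)-2,3-dimethyl-6-oxooxane-2-carboxylate
Product: 33 methyl (2S,3S,5S)-5-ethyl-2,3-dimethyl-6-oxooxane-2-carboxylate, via lithium enolate 32 (not isolated)
Conditions: LiN(i-Pr)2, THF, −78 °C; EtI, DMPU, −78 → −30 °C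
Reagents that add atoms: iodoethane, CCI
Why: Kinetic alkylation of a δ-lactone enolate. In the half-chair with the C3' methyl pseudo-equatorial the electrophile enters axially, syn only to the C3' hydrogen, which places ethyl trans to that methyl, as in the known alkylations of Prelog–Djerassi-type lactone enolates.

Step 22
Reactants: 33 methyl (2S,3S,5S)-5-ethyl-2,3-dimethyl-6-oxooxane-2-carboxylate
Product: 35 (2S,3S,5S)-5-ethyl-2,3-dimethyl-6-oxooxane-2-carboxylic acid, via hydroxy diacid 34 (not isolated)
Conditions: LiOH, THF/MeOH/H2O, 50 °C; 2 M HCl to pH 1, rt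
Reagents that add atoms: lithium hydroxide, [Li+].[OH-]; water, O
Why: Saponification opens the lactone and cleaves the methyl ester; on acidification only the δ-lactone can reform. Carboxylate α-centres do not epimerise under these conditions.

Step 23
Reactants: 17 ring alkyne; 36 trimethylaluminium; 21 (S)-epoxide
Product: 39 coupled (E)-olefin (ring as in 17; C1 bears the (2E,5S)-5-hydroxy-6-methyl-6-silyloxyhept-2-en-2-yl chain), via alkenylalane 37 (not isolated), via lithium alanate 38 (not isolated)
Conditions: 36 (2.5 equiv), Cp2ZrCl2 (0.5 equiv), (CH2Cl)2, rt; volatiles off in vacuo; hexane, n-BuLi (1.05 equiv), −78 → 0 °C; 21 (2 equiv), THF, 0 °C → rt; aq. KNaC4H4O6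
Reagents that add atoms: none
Why: Zirconium-catalysed carboalumination (Negishi) followed by epoxide opening by the derived alkenylalanate, a known one-flask sequence for terminal alkynes and monosubstituted epoxides. Cp2ZrCl2 and AlMe3 form a methylzirconium species that adds methyl and metal syn across the ethynyl group with methyl on the internal carbon C7, and transmetalation leaves the (E)-alkenyldimethylalane 37. n-BuLi turns the weakly nucleophilic alane into the tetracoordinate alanate 38, from which the sp2 carbon migrates in preference to methyl or butyl. The alanate attacks epoxide 21 at its CH2 in an SN2 manner (the other carbon is shielded by the quaternary silyloxy centre), so C8–C9 forms with retention of olefin geometry and C10 keeps the configuration of 21. No ring closes and no stereocentre is created. The selectivities needed are regiochemistry and syn addition in the carbometalation, exclusive alkenyl transfer and attack at the terminal epoxide carbon, all inherent in the reagents. The substrate helps by offering only ethers and a tertiary tert-butyldimethylsilyl ether on O11 that should not shift to the new O10 alkoxide. Removing excess AlMe3 before n-BuLi keeps methylalanates from competing for the epoxide.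

Step 24
Reactants: 39 coupled (E)-olefin
Product: 40 triol (4β-, 5β- and 10-hydroxyls free; O3 p-methoxybenzyl; O6 and O11 silyl)
Conditions: PPTS (0.3 equiv), MeOH, 50 °C
Reagents that add atoms: none
Why: Acid-catalysed transketalisation removes the acetonide; the hindered secondary and the tertiary silyl ethers, the benzyl ether and the trisubstituted olefin tolerate pyridinium tosylate.

Step 25
Reactants: 40 triol; 41 angelic acid
Product: 43 5,10-di-O-angelate (4β-hydroxyl free), via mixed anhydride 42 (not isolated)
Conditions: 41 (6 equiv), 2,4,6-Cl3C6H2COCl (6 equiv), Et3N, PhMe, rt; then 40, 80 °C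
Reagents that add atoms: none
Why: Yamaguchi-type acylation with the preformed mixed anhydride and no nucleophilic catalyst, the conditions known to deliver angelates without Z-to-E isomerisation. Both secondary hydroxyls react and the tertiary O4 does not.

Step 26
Reactants: 43 5,10-di-O-angelate
Product: 44 3α-alcohol
Conditions: DDQ, CH2Cl2/pH 7 buffer, 0 °C
Reagents that add atoms: none
Why: Oxidative cleavage of the p-methoxybenzyl ether; water intercepts the oxocarbenium ion, and the trans-diaxial O4 cannot close an anisylidene acetal.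

Step 27
Reactants: 44 3α-alcohol; 35 (2S,3S,5S)-5-ethyl-2,3-dimethyl-6-oxooxane-2-carboxylic acid
Product: 46 triester (O3 lactone-acyl; O5 and O10 angelates; O6 and O11 silyl), via acid chloride 45 (not isolated)
Conditions: 35 (3 equiv), Me2C=C(Cl)NMe2, CH2Cl2, 0 °C → rt; then 44, DMAP, PhMe, 50 °C
Reagents that add atoms: none
Why: The acid chloride is made under neutral conditions (Ghosez reagent) and has no α-hydrogen, so no ketene can form; acylation through the acylpyridinium ion reaches the secondary O3 while the tertiary O4 stays free. The mild base leaves C5' of the lactone alone.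

Step 28
Reactants: 46 triester
Product: 47 (7R,8R)-epoxide
Conditions: D-fructose-derived Shi ketone (0.5 equiv), KHSO5 (as 2KHSO5·KHSO4·K2SO4), K2CO3, Bu4NHSO4, Na2B4O7/Na2EDTA buffer, MeCN/CH2(OMe)2/H2O, 0 °C
Reagents that add atoms: potassium peroxymonosulfate, [K+].[O-]S(=O)(=O)OO
Why: Shi epoxidation of an (E)-trisubstituted olefin; by the spiro transition-state model the D-fructose ketone gives the (R,R) epoxide, setting C8 under reagent control. The electron-poor angelate olefins are not attacked by the dioxirane.

Step 29
Reactants: 47 (7R,8R)-epoxide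
Product: 48 (8R)-allylic alcohol with C7=C14 (the 6,11-bis-silyl ether of the target)
Conditions: Cp2TiCl2 (2.5 equiv), Mn dust, THF, rt (gives Cp2TiCl); then 47, rt; aq. NaH2PO4
Reagents that add atoms: none
Why: Epoxide opening by trivalent titanium (Nugent–RajanBabu): electron transfer cleaves the C7–O bond to the tertiary radical, a second Cp2TiCl traps it and β-hydride elimination takes a hydrogen from the unhindered C14 methyl. The C8–O bond is never broken, so C8 stays R.

Step 30
Reactants: 48 (8R)-allylic alcohol
Product: 49 CNP0148734.1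
Conditions: HF·pyridine, pyridine, THF, 0 °C → rt
Reagents that add atoms: none
Why: Buffered acidic fluoride removes both silyl ethers (the tertiary one slowly) without the acyl migration or angelate isomerisation that basic fluoride would invite.

## Compound list

1 | (S)-carvone | C=C(C)[C@H]1CC=C(C)C(=O)C1 | starting material
2 | potassium dienolate of 1 | [K+].C=C(C)[C@H]1CC=C(C)C([O-])=C1 | intermediate
3 | 6α-hydroxycarvone, (5R,6R)-6-hydroxy-2-methyl-5-(prop-1-en-2-yl)cyclohex-2-en-1-one | C=C(C)[C@H]1CC=C(C)C(=O)[C@@H]1O | intermediate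
4 | 6α-(tert-butyldimethylsilyloxy)carvone | C=C(C)[C@H]1CC=C(C)C(=O)[C@@H]1O[Si](C)(C)C(C)(C)C | intermediate
5 | allylic alcohol, 5β-hydroxy-6α-silyloxy-4-methyl-1β-isopropenylcyclohex-3-ene | C=C(C)[C@H]1CC=C(C)[C@@H](O)[C@@H]1O[Si](C)(C)C(C)(C)C | intermediate
6 | 3β,4β-epoxy alcohol | C=C(C)[C@H]1C[C@H]2O[C@@]2(C)[C@@H](O)[C@@H]1O[Si](C)(C)C(C)(C)C | intermediate
7 | 3α,4β,5β-triol | C=C(C)[C@H]1C[C@H](O)[C@@](C)(O)[C@@H](O)[C@@H]1O[Si](C)(C)C(C)(C)C | intermediate
8 | 4β,5β-acetonide, 3α-hydroxyl free | C=C(C)[C@H]1C[C@H](O)[C@@]2(C)OC(C)(C)O[C@H]2[C@@H]1O[Si](C)(C)C(C)(C)C | intermediate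
9 | 3α-(4-methoxybenzyl) ether, 6α-silyl ether | C=C(C)[C@H]1C[C@H](OCc3ccc(OC)cc3)[C@@]2(C)OC(C)(C)O[C@H]2[C@@H]1O[Si](C)(C)C(C)(C)C | intermediate
10 | 6α-alcohol | C=C(C)[C@H]1C[C@H](OCc3ccc(OC)cc3)[C@@]2(C)OC(C)(C)O[C@H]2[C@@H]1O | intermediate
11 | C6 ketone | C=C(C)[C@H]1C[C@H](OCc3ccc(OC)cc3)[C@@]2(C)OC(C)(C)O[C@H]2C1=O | intermediate
12 | 6β-alcohol | C=C(C)[C@H]1C[C@H](OCc3ccc(OC)cc3)[C@@]2(C)OC(C)(C)O[C@H]2[C@H]1O | intermediate
13 | 6β-(tert-butyldimethylsilyl) ether | C=C(C)[C@H]1C[C@H](OCc3ccc(OC)cc3)[C@@]2(C)OC(C)(C)O[C@H]2[C@H]1O[Si](C)(C)C(C)(C)C | intermediate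
14 | methyl ketone (1β-acetyl) | CC(=O)[C@H]1C[C@H](OCc3ccc(OC)cc3)[C@@]2(C)OC(C)(C)O[C@H]2[C@H]1O[Si](C)(C)C(C)(C)C | intermediate
15 | lithium enolate of 14 (methyl side) | [Li+].C=C([O-])[C@H]1C[C@H](OCc3ccc(OC)cc3)[C@@]2(C)OC(C)(C)O[C@H]2[C@H]1O[Si](C)(C)C(C)(C)C | intermediate
16 | enol diethyl phosphate | C=C(OP(=O)(OCC)OCC)[C@H]1C[C@H](OCc3ccc(OC)cc3)[C@@]2(C)OC(C)(C)O[C@H]2[C@H]1O[Si](C)(C)C(C)(C)C | intermediate
17 | ring alkyne, 1β-ethynyl-3α-(4-methoxybenzyloxy)-4β,5β-isopropylidenedioxy-4α-methyl-6β-silyloxycyclohexane | C#C[C@H]1C[C@H](OCc3ccc(OC)cc3)[C@@]2(C)OC(C)(C)O[C@H]2[C@H]1O[Si](C)(C)C(C)(C)C | intermediate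
18 | 2-methylbut-3-en-2-ol | C=CC(C)(C)O | starting material
19 | tert-butyldimethyl[(2-methylbut-3-en-2-yl)oxy]silane | C=CC(C)(C)O[Si](C)(C)C(C)(C)C | intermediate
20 | racemic tert-butyldimethyl{[2-(oxiran-2-yl)propan-2-yl]oxy}silane | CC(C)(O[Si](C)(C)C(C)(C)C)C1CO1 | intermediate
21 | (S)-tert-butyldimethyl{[2-(oxiran-2-yl)propan-2-yl]oxy}silane | CC(C)(O[Si](C)(C)C(C)(C)C)[C@@H]1CO1 | intermediate
22 | S-ethyl propanethioate | CCC(=O)SCC | starting material
23 | lithium enolate of 22 | [Li+].C/C=C(\SCC)[O-] | intermediate
24 | (Z)-1-(ethylsulfanyl)-1-(trimethylsilyloxy)prop-1-ene | C/C=C(\SCC)O[Si](C)(C)C | intermediate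
25 | methyl pyruvate | CC(=O)C(=O)OC | starting material
26 | O-trimethylsilyl ether of 27 | COC(=O)[C@@](C)(O[Si](C)(C)C)[C@@H](C)C(=O)SCC | intermediate
27 | methyl (2S,3R)-4-(ethylsulfanyl)-2-hydroxy-2,3-dimethyl-4-oxobutanoate | COC(=O)[C@@](C)(O)[C@@H](C)C(=O)SCC | intermediate
28 | methyl (2S,3R)-2-hydroxy-2,3-dimethyl-4-oxobutanoate | COC(=O)[C@@](C)(O)[C@@H](C)C=O | intermediate
29 | dimethyl (2S,3S,4E)-2-hydroxy-2,3-dimethylhex-4-enedioate | COC(=O)[C@@](C)(O)[C@@H](C)/C=C/C(=O)OC | intermediate
30 | dimethyl (2S,3S)-2-hydroxy-2,3-dimethylhexanedioate | COC(=O)[C@@](C)(O)[C@@H](C)CCC(=O)OC | intermediate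
31 | methyl (2S,3S)-2,3-dimethyl-6-oxooxane-2-carboxylate | COC(=O)[C@@]1(C)OC(=O)CC[C@@H]1C | intermediate
32 | lithium enolate of 31 | [Li+].COC(=O)[C@@]1(C)OC([O-])=CC[C@@H]1C | intermediate
33 | methyl (2S,3S,5S)-5-ethyl-2,3-dimethyl-6-oxooxane-2-carboxylate | COC(=O)[C@@]1(C)OC(=O)[C@@H](CC)C[C@@H]1C | intermediate
34 | (2S,3S,5S)-5-ethyl-2-hydroxy-2,3-dimethylhexanedioic acid | OC(=O)[C@@](C)(O)[C@@H](C)C[C@H](CC)C(=O)O | intermediate
35 | (2S,3S,5S)-5-ethyl-2,3-dimethyl-6-oxooxane-2-carboxylic acid | OC(=O)[C@@]1(C)OC(=O)[C@@H](CC)C[C@@H]1C | intermediate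
36 | trimethylaluminium | C[Al](C)C | starting material
37 | (E)-alkenyldimethylalane from 17 | C/C(=C\[Al](C)C)[C@H]1C[C@H](OCc3ccc(OC)cc3)[C@@]2(C)OC(C)(C)O[C@H]2[C@H]1O[Si](C)(C)C(C)(C)C | intermediate
38 | lithium (E)-alkenyl(butyl)dimethylalanate | [Li+].CCCC[Al-](C)(C)/C=C(\C)[C@H]1C[C@H](OCc3ccc(OC)cc3)[C@@]2(C)OC(C)(C)O[C@H]2[C@H]1O[Si](C)(C)C(C)(C)C | intermediate
39 | coupled (E)-C7=C8 olefin, 10-hydroxyl free, O11 silyl | C/C(=C\C[C@H](O)C(C)(C)O[Si](C)(C)C(C)(C)C)[C@H]1C[C@H](OCc3ccc(OC)cc3)[C@@]2(C)OC(C)(C)O[C@H]2[C@H]1O[Si](C)(C)C(C)(C)C | intermediate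
40 | 4β,5β,10-triol | C/C(=C\C[C@H](O)C(C)(C)O[Si](C)(C)C(C)(C)C)[C@H]1C[C@H](OCc2ccc(OC)cc2)[C@@](C)(O)[C@@H](O)[C@H]1O[Si](C)(C)C(C)(C)C | intermediate
41 | angelic acid | C/C=C(/C)C(=O)O | starting material
42 | angelic 2,4,6-trichlorobenzoic anhydride | C/C=C(/C)C(=O)OC(=O)c1c(Cl)cc(Cl)cc1Cl | intermediate
43 | 5,10-di-O-angelate | C/C(=C\C[C@H](OC(=O)/C(C)=C\C)C(C)(C)O[Si](C)(C)C(C)(C)C)[C@H]1C[C@H](OCc2ccc(OC)cc2)[C@@](C)(O)[C@@H](OC(=O)/C(C)=C\C)[C@H]1O[Si](C)(C)C(C)(C)C | intermediate
44 | 3α-alcohol | C/C(=C\C[C@H](OC(=O)/C(C)=C\C)C(C)(C)O[Si](C)(C)C(C)(C)C)[C@H]1C[C@H](O)[C@@](C)(O)[C@@H](OC(=O)/C(C)=C\C)[C@H]1O[Si](C)(C)C(C)(C)C | intermediate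
45 | acid chloride of 35 | ClC(=O)[C@@]1(C)OC(=O)[C@@H](CC)C[C@@H]1C | intermediate
46 | triester with (E)-C7=C8 olefin | C/C(=C\C[C@H](OC(=O)/C(C)=C\C)C(C)(C)O[Si](C)(C)C(C)(C)C)[C@H]1C[C@H](OC(=O)[C@@]2(C)OC(=O)[C@@H](CC)C[C@@H]2C)[C@@](C)(O)[C@@H](OC(=O)/C(C)=C\C)[C@H]1O[Si](C)(C)C(C)(C)C | intermediate
47 | (7R,8R)-epoxide | C[C@@]1(O[C@@H]1C[C@H](OC(=O)/C(C)=C\C)C(C)(C)O[Si](C)(C)C(C)(C)C)[C@H]2C[C@H](OC(=O)[C@@]3(C)OC(=O)[C@@H](CC)C[C@@H]3C)[C@@](C)(O)[C@@H](OC(=O)/C(C)=C\C)[C@H]2O[Si](C)(C)C(C)(C)C | intermediate
48 | (8R)-allylic alcohol, 6,11-bis-silyl ether of the target | C=C([C@H](O)C[C@H](OC(=O)/C(C)=C\C)C(C)(C)O[Si](C)(C)C(C)(C)C)[C@H]1C[C@H](OC(=O)[C@@]2(C)OC(=O)[C@@H](CC)C[C@@H]2C)[C@@](C)(O)[C@@H](OC(=O)/C(C)=C\C)[C@H]1O[Si](C)(C)C(C)(C)C | intermediate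
49 | CNP0148734.1 | C=C([C@H](O)C[C@H](OC(=O)/C(C)=C\C)C(C)(C)O)[C@H]1C[C@H](OC(=O)[C@@]2(C)OC(=O)[C@@H](CC)C[C@@H]2C)[C@@](C)(O)[C@@H](OC(=O)/C(C)=C\C)[C@H]1O | target

## Step count and weak points

Total: 30 steps. Longest linear sequence: 21 steps (steps 1–13 and 23–30, from (S)-carvone).

Step 23 (key step). What may go wrong: slow or incomplete carbometalation of a hindered alkyne flanked by Lewis-basic ethers; Lewis-acid opening of the acetonide by AlMe3; poor transfer from the alanate to an epoxide next to a quaternary centre; a 1,2-silyl shift from O11 to the new O10 alkoxide. Fallback: from 17 the methylalumination is quenched with iodine to give the (E)-vinyl iodide F1. Halogen–lithium exchange (t-BuLi, Et2O, −78 °C) and BF3·OEt2-assisted opening of epoxide 21 by the alkenyllithium then return to 39. The same two bonds are made in two flasks, and the epoxide opening takes place at −78 °C.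

Step 27. What may go wrong: low conversion, because an axial neopentyl-type alcohol meets an α-quaternary acyl donor; forcing then risks angelate isomerisation and epimerisation α to the lactone carbonyl. Fallback: the order of the esterifications is changed so that O3 is acylated while O4 is still tied back in the acetonide and no other hydroxyl is free. From 39, the 10-hydroxyl alone is angeloylated as in step 25 to give the 10-angelate F6. DDQ frees O3 to give the 3α-alcohol F7. Acylation with 45, now with a large excess, gives the acetonide ester F8. PPTS in methanol gives the 4β,5β-diol F9, and a second angeloylation at O5 returns to 46.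

Step 28. What may go wrong: poor facial selectivity if the bulky ring next to C7 is mismatched with the ketone, and slow turnover with long exposure of three esters to pH 10. Fallback: C8 is set by ketone reduction instead. From 46, m-CPBA gives the mixture of trans epoxides F10. Cp2TiCl as in step 29 gives the C8-epimeric allylic alcohols F11. Dess–Martin periodinane gives the enone F12, and (S)-2-methyl-CBS-oxazaborolidine with BH3·SMe2 (the alkenyl side as the large group) returns to 48.

Step 29. What may go wrong: elimination toward C1 instead of C14, hydrogen capture by the tertiary radical to give the saturated alcohol, or capture of C7 by the C4 hydroxyl. Fallback: an ionic isomerisation. From 47, Me3SiOTf with 2,6-lutidine and then DBU (epoxide to allylic silyl ether, proton loss from the unhindered methyl, C8–O untouched) gives the 4,8-bis(trimethylsilyl) ether F13. The fluoride treatment of step 30 then leads directly to 49.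

Step 21. What may go wrong: insufficient facial selectivity in the enolate alkylation, O-alkylation, or attack of the enolate on the neighbouring ester. Fallback: C5' is set by catalyst instead. From 27, Fukuyama reduction as in step 19 and Horner–Wadsworth–Emmons reaction of aldehyde 28 with triethyl 2-phosphonobutanoate give the (E)-2-ethyl enoate F4. LiOH gives the unsaturated hydroxy diacid F5. Hydrogenation with Ru(OAc)2(BINAP), the method established for 2-alkyl-2-alkenoic acids, gives 34, which lactonises on acidification to 35.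

Step 13. What may go wrong: enolisation toward C1 with epimerisation or loss of the C6 silyloxy group, and incomplete elimination or allene formation. Fallback: a route without a ketone enolate. From 14, hydrazine gives the hydrazone F2. Iodine with tetramethylguanidine gives the 2-iodoalkene F3, and NaN(SiMe3)2 eliminates hydrogen iodide to return to 17.

## Further compounds

F1 | step 23 | (E)-vinyl iodide from 17 | C/C(=C\I)[C@H]1C[C@H](OCc3ccc(OC)cc3)[C@@]2(C)OC(C)(C)O[C@H]2[C@H]1O[Si](C)(C)C(C)(C)C
F2 | step 13 | hydrazone of 14 | CC(=NN)[C@H]1C[C@H](OCc3ccc(OC)cc3)[C@@]2(C)OC(C)(C)O[C@H]2[C@H]1O[Si](C)(C)C(C)(C)C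
F3 | step 13 | 2-iodoalkene | C=C(I)[C@H]1C[C@H](OCc3ccc(OC)cc3)[C@@]2(C)OC(C)(C)O[C@H]2[C@H]1O[Si](C)(C)C(C)(C)C
F4 | step 21 | 6-ethyl 1-methyl (2S,3S,4E)-5-ethyl-2-hydroxy-2,3-dimethylhex-4-enedioate | COC(=O)[C@@](C)(O)[C@@H](C)/C=C(\CC)C(=O)OCC
F5 | step 21 | (2S,3S,4E)-5-ethyl-2-hydroxy-2,3-dimethylhex-4-enedioic acid | OC(=O)[C@@](C)(O)[C@@H](C)/C=C(\CC)C(=O)O
F6 | step 27 | 10-angelate of 39 | C/C(=C\C[C@H](OC(=O)/C(C)=C\C)C(C)(C)O[Si](C)(C)C(C)(C)C)[C@H]1C[C@H](OCc3ccc(OC)cc3)[C@@]2(C)OC(C)(C)O[C@H]2[C@H]1O[Si](C)(C)C(C)(C)C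
F7 | step 27 | 3α-alcohol with acetonide | C/C(=C\C[C@H](OC(=O)/C(C)=C\C)C(C)(C)O[Si](C)(C)C(C)(C)C)[C@H]1C[C@H](O)[C@@]2(C)OC(C)(C)O[C@H]2[C@H]1O[Si](C)(C)C(C)(C)C
F8 | step 27 | 3-O-lactone-acyl ester with acetonide | C/C(=C\C[C@H](OC(=O)/C(C)=C\C)C(C)(C)O[Si](C)(C)C(C)(C)C)[C@H]1C[C@H](OC(=O)[C@@]3(C)OC(=O)[C@@H](CC)C[C@@H]3C)[C@@]2(C)OC(C)(C)O[C@H]2[C@H]1O[Si](C)(C)C(C)(C)C
F9 | step 27 | 4β,5β-diol with O3 ester and O10 angelate | C/C(=C\C[C@H](OC(=O)/C(C)=C\C)C(C)(C)O[Si](C)(C)C(C)(C)C)[C@H]1C[C@H](OC(=O)[C@@]2(C)OC(=O)[C@@H](CC)C[C@@H]2C)[C@@](C)(O)[C@@H](O)[C@H]1O[Si](C)(C)C(C)(C)C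
F10 | step 28 | mixture of the two trans C7–C8 epoxides of 46 | CC1(OC1C[C@H](OC(=O)/C(C)=C\C)C(C)(C)O[Si](C)(C)C(C)(C)C)[C@H]2C[C@H](OC(=O)[C@@]3(C)OC(=O)[C@@H](CC)C[C@@H]3C)[C@@](C)(O)[C@@H](OC(=O)/C(C)=C\C)[C@H]2O[Si](C)(C)C(C)(C)C
F11 | step 28 | C8-epimeric allylic alcohols | C=C(C(O)C[C@H](OC(=O)/C(C)=C\C)C(C)(C)O[Si](C)(C)C(C)(C)C)[C@H]1C[C@H](OC(=O)[C@@]2(C)OC(=O)[C@@H](CC)C[C@@H]2C)[C@@](C)(O)[C@@H](OC(=O)/C(C)=C\C)[C@H]1O[Si](C)(C)C(C)(C)C
F12 | step 28 | C8 enone | C=C(C(=O)C[C@H](OC(=O)/C(C)=C\C)C(C)(C)O[Si](C)(C)C(C)(C)C)[C@H]1C[C@H](OC(=O)[C@@]2(C)OC(=O)[C@@H](CC)C[C@@H]2C)[C@@](C)(O)[C@@H](OC(=O)/C(C)=C\C)[C@H]1O[Si](C)(C)C(C)(C)C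
F13 | step 29 | 4,8-bis(trimethylsilyl) ether of 48 | C=C([C@H](O[Si](C)(C)C)C[C@H](OC(=O)/C(C)=C\C)C(C)(C)O[Si](C)(C)C(C)(C)C)[C@H]1C[C@H](OC(=O)[C@@]2(C)OC(=O)[C@@H](CC)C[C@@H]2C)[C@@](C)(O[Si](C)(C)C)[C@@H](OC(=O)/C(C)=C\C)[C@H]1O[Si](C)(C)C(C)(C)C
A1 | alternative 1 | open-chain bis(methyl enol ether) | C=C(OC)[C@@](C)(O[Si](CC)(CC)CC)[C@H]1OC(C)(C)O[C@H]1/C=C/OC
A2 | alternative 1 | cyclohexane with C3 dimethyl ketal and C7 dimethyl acetal | COC(OC)[C@H]1CC(OC)(OC)[C@@](C)(O[Si](CC)(CC)CC)[C@H]2OC(C)(C)O[C@@H]12
A3 | alternative 2 | 1,7-diene | C=C[C@@H](CO[Si](C)(C)C(C)(C)C)C[C@H](OCc1ccc(OC)cc1)[C@@](C)(O)C=C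
A4 | alternative 2 | cyclohex-5-ene with C1, C3 and C4 stereocentres | CC(C)(C)[Si](C)(C)OC[C@H]1C[C@H](OCc2ccc(OC)cc2)[C@@](C)(O)C=C1
A5 | alternative 3 | open-chain keto aldehyde | C=C([C@@H]1OC(C)(C)O[C@H](C(C)(C)O[Si](CC)(CC)CC)C1)[C@@H](C[C@H](O[Si](CC)(CC)CC)C(C)=O)[C@H](O[Si](C)(C)C(C)(C)C)C=O
A6 | alternative 3 | reclosed cyclohexane cis-4,5-diol | C=C([C@@H]1OC(C)(C)O[C@H](C(C)(C)O[Si](CC)(CC)CC)C1)[C@H]2C[C@H](O[Si](CC)(CC)CC)[C@@](C)(O)[C@@H](O)[C@H]2O[Si](C)(C)C(C)(C)C
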